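(Readings and results come from a simulation from invented constants, and the scatter is random.)

In the first minutes target rose fast. Maple read 9.1 % at 4.00 min, a mean rate of 0.0227 min⁻¹ in fractions of the charge, and birch read 19.8 % at 8.00 min, or 0.0248 min⁻¹. That rate did not last. Maple's mean rate up to 12.0 min was lower by a factor of 1.67, and between 12.0 min and 50.0 min the flask lost 0.00200 min⁻¹. Each step up in second nucleophile, 2.5 equiv to 5 equiv to 10 equiv, divided the last reading by 1.62 and then 2.17.

| flask | substrate | first nucleophile | second nucleophile | remark | time |
|---|---|---|---|---|---|
| maple | 10 mM | 1.5 equiv | 5 equiv | run made earlier |  |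
| birch | 10 mM | 1.5 equiv | 2.5 equiv | run made earlier |  |
| alder | 10 mM | 1.5 equiv | 10 equiv | run made earlier |  |
| north-east | 10 mM (fed, over 1.0 h) | 1.50 equiv | 5.00 equiv | all else is in the flask from the start; the feed brings no volume worth counting | 80 min |
| south | 10 mM | 1.50 equiv | 5.00 equiv | everything together at the start | 80 min |
| north-west | 10 mM (fed, over 15 min) | 1.50 equiv | 5.00 equiv | all else is in the flask from the start; the feed brings no volume worth counting | 80 min |
| north | 10 mM | 1.50 equiv | 5.00 equiv (fed, over 1.0 h) | all else is in the flask from the start; the feed brings no volume worth counting | 80 min |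

| run | time / min | target / % |
|---|---|---|
| maple | 4.00 | 9.1 |
| maple | 12.0 | 16.3 |
| maple | 25.0 | 12.8 |
| maple | 30.0 | 11.3 |
| maple | 50.0 | 8.7 |
| maple | 60.0 | 8.1 |
| maple | 80.0 | 8.9 |
| birch | 8.00 | 19.8 |
| birch | 12.0 | 20.0 |
| birch | 20.0 | 19.3 |
| birch | 25.0 | 17.7 |
| birch | 40.0 | 15.7 |
| birch | 60.0 | 14.4 |
| birch | 90.0 | 14.4 |
| alder | 15.0 | 8.2 |
| alder | 30.0 | 7.1 |
| alder | 40.0 | 5.1 |
| alder | 60.0 | 6.1 |
| alder | 80.0 | 3.0 |
| alder | 90.0 | 4.1 |

(standard deviation of a reading: 1 percentage point)



* the flask that comes out highest in amount of target, in percent of the substrate charged, or "all alike" when all lie within 1.5 percentage points (north-east / south / north-west / north / all alike)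
* target at the end, in percent of the substrate charged, north-east
* target at the end, in percent of the substrate charged, south
* target at the end, in percent of the substrate charged, north-west
* target at the end, in percent of the substrate charged, north

So I carried one quantity, the late product: the last target fraction times the dose of second nucleophile, in equivalents of a 10 mM charge.

birch 0.360 equiv, maple 0.445 equiv, alder 0.410 equiv

mean: 0.405 equiv

For south I reckoned 8.10 %. North-east and north-west hold the full dose from the start, so I put them near that figure, with north-east somewhat above it, its feed closing 20.0 min before the end. North's feed reaches birch's dose at 30.0 min, so I expected it near birch's 14.4 %, more than south.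

The forecast named north as highest, with 10 % for north-east, 8.5 % for south, 8.8 % for north-west and 13.5 % for north: “Feeding the second nucleophile keeps it low early, so target builds high.” My north lay 0.9 percentage points above the forecast's.

The flasks gave 10.3 % in north-east, 8.31 % in south, 8.69 % in north-west and 14.6 % in north, so north came out highest and the forecast stands within its tolerance.

    substrate ⇌ intermediate (K = 0.0100, k = 0.00130 s⁻¹)
    first nucleophile + intermediate → target (k = 130 L mol⁻¹ s⁻¹)
    second nucleophile + intermediate → other capture product (k = 28.0 L mol⁻¹ s⁻¹)
    second nucleophile + target → over-reaction product (k = 0.00880 L mol⁻¹ s⁻¹)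
    target ⇌ isomer of the product (K = 2.70, k = 0.00230 s⁻¹)

For the order to turn with north-east held at its figure, north has to fall by its lead of 4.3 points; north moved 5 points at 9.12 equiv of second nucleophile. South's late product came to 0.416 equiv, with second nucleophile at 87 % of its charge, a pseudo-first-order excess. South's recipe at 40 mM substrate carries a dose of 20.0 equiv on the same count, so 0.405 equiv gives 2.02 %; that flask gave 2.35 %.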